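**Strategy.** The isovalerate sits on C2', between the carbinol carbons C1' (bonded to C6 of benzene ring A) and C3'. Exchanging its ester oxygen for a C–C bond gives a 2-acyl-1,3-diol, an aldol pattern whose C1'–C2' bond comes from a syn-aldol of 7-methoxycoumarin-6-carbaldehyde. A late Baeyer–Villiger oxidation of the isobutyl ketone then inserts oxygen between C2' and the ketone carbon with retention, making C2'–O and O–C(acyl) in one operation, so the ester cannot end up on O1' or O3'. The electron-poor C3=C4 bond of pyranone ring B stays inert. The precursor is the trans-4-aryl-5-(3-methylbutanoyl)-2,2,6,6-tetramethyl-1,3-dioxane, with O1' and O3' tied as an acetonide.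

Key step: step 10

Remark on the chemistry: C1'–C3' are the side-chain carbons counted from the coumarin; ring A is the benzene ring and ring B the pyranone ring. The tetramethyl-1,3-dioxane is expected to sit in a twist-boat, because a chair would place the C2 and C6 methyls syn-axial; the 4,5-trans relationship is unaffected.
Assumption: (S)-4-benzyl-1,3-thiazolidine-2-thione and isobutylzinc bromide (0.5 M in THF) are purchased.

**Step 1**
Reactants: 1 4-bromoresorcinol (4-bromobenzene-1,3-diol)
Product: 2 6-bromo-7-hydroxy-2H-chromen-2-one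
Conditions: DL-malic acid (1.1 equiv), conc. H2SO4, 100 °C
Reagents that add atoms: DL-malic acid, OC(CC(=O)O)C(=O)O
Why: Pechmann condensation: in sulfuric acid malic acid loses CO and water to give formylacetic acid, which should attack the one unhindered ring position activated by both hydroxyls (ortho to one, para to the other) and lactonise, placing bromine on C6 and the free hydroxyl on C7.

**Step 2**
Reactants: 2 6-bromo-7-hydroxy-2H-chromen-2-one
Product: 3 6-bromo-7-methoxy-2H-chromen-2-one
Conditions: MeI, K2CO3, acetone, reflux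
Reagents that add atoms: iodomethane, CI
Why: Williamson O-methylation of the acidic C7 phenol under anhydrous carbonate conditions, which should leave the lactone closed.

**Step 3**
Reactants: 3 6-bromo-7-methoxy-2H-chromen-2-one
Product: 4 7-methoxy-2-oxo-2H-chromene-6-carbaldehyde
Conditions: Pd(OAc)2 (1 mol%), P(1-Ad)2(n-Bu) (3 mol%), TMEDA (1 equiv), CO/H2 (1:1, 5 bar), toluene, 100 °C
Reagents that add atoms: carbon monoxide, [C-]#[O+]
Why: Palladium-catalysed reductive carbonylation (formylation) of an aryl bromide with synthesis gas (oxidative addition to zerovalent palladium, CO insertion, hydrogenolysis of the acylpalladium) tolerates esters and should not touch the lactone or the conjugated C3=C4 bond under CO.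

**Step 4**
Reactants: 5 3-hydroxy-3-methylbutanoic acid
Product: 7 3-methyl-3-(triethylsilyloxy)butanoic acid, via bis-silylated ester 6 (not isolated)
Conditions: TESCl (2.3 equiv), imidazole (4.5 equiv), DMF, rt; then H2O, THF, rt; work-up at pH 4
Reagents that add atoms: chlorotriethylsilane, CC[Si](Cl)(CC)CC
Why: Silylation of hydroxyl and carboxyl groups followed by selective hydrolysis of the labile silyl ester is the standard route to a silyl-protected hydroxy acid, and the tertiary triethylsilyl ether should survive the water treatment.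

**Step 5**
Reactants: 7 3-methyl-3-(triethylsilyloxy)butanoic acid; 8 (S)-4-benzyl-1,3-thiazolidine-2-thione
Product: 9 (S)-4-benzyl-3-[3-methyl-3-(triethylsilyloxy)butanoyl]-1,3-thiazolidine-2-thione
Conditions: DCC (1.1 equiv), DMAP (0.1 equiv), CH2Cl2, 0 °C to rt
Reagents that add atoms: none
Why: Carbodiimide (Steglich-type) N-acylation of the thiazolidinethione with DMAP as acyl-transfer catalyst is routine, and the auxiliary stereocentre is not involved.

**Step 6**
Reactants: 9 (S)-4-benzyl-3-[3-methyl-3-(triethylsilyloxy)butanoyl]-1,3-thiazolidine-2-thione; 4 7-methoxy-2-oxo-2H-chromene-6-carbaldehyde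
Product: 11 (S)-4-benzyl-3-[(2R,3S)-3-hydroxy-3-(7-methoxy-2-oxo-2H-chromen-6-yl)-2-[2-(triethylsilyloxy)propan-2-yl]propanoyl]-1,3-thiazolidine-2-thione, via chlorotitanium Z-enolate 10 (not isolated)
Conditions: TiCl4 (1.05 equiv), iPr2NEt (1.1 equiv), NMP (1.0 equiv), CH2Cl2, 0 °C; then 4 (1.1 equiv), −78 to 0 °C; aq. NH4Cl
Reagents that add atoms: none
Why: Titanium-enolate aldol of an N-acyl thiazolidinethione in its non-chelated (Evans-syn) mode: soft enolisation gives Z-enolate 10, NMP occupies the free site on titanium so the thiocarbonyl cannot chelate, and the aldehyde adds through a chair Zimmerman–Traxler transition state to the enolate face opposite the benzyl group, which should set C2' (2R) and C1' (3S) together as the syn pair.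

**Step 7**
Reactants: 11 the syn-aldol adduct
Product: 12 S-ethyl (2R,3S)-3-hydroxy-3-(7-methoxy-2-oxo-2H-chromen-6-yl)-2-[2-(triethylsilyloxy)propan-2-yl]propanethioate
Conditions: EtSH (5 equiv), K2CO3 (0.2 equiv), MeCN, 0 °C to rt
Reagents that add atoms: ethanethiol, CCS
Why: The twisted, activated N-acyl thiazolidinethione undergoes acyl substitution by thiolate under catalytic base (the released auxiliary anion regenerates thiolate), a standard auxiliary displacement that needs neither hydroxide nor hydride and should spare the lactone, the silyl ether and the aldol hydroxyl.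

**Step 8**
Reactants: 12 the hydroxy silyloxy thioester
Product: 14 S-ethyl (4S,5R)-4-(7-methoxy-2-oxo-2H-chromen-6-yl)-2,2,6,6-tetramethyl-1,3-dioxane-5-carbothioate, via diol thioester 13 (not isolated)
Conditions: CSA (0.1 equiv), MeOH (3 equiv), Me2C(OMe)2/CH2Cl2 (1:2), 0 °C to rt; Et3N quench
Reagents that add atoms: 2,2-dimethoxypropane, COC(C)(C)OC
Why: Acid-catalysed methanolysis of the triethylsilyl ether and transketalisation in the same flask, a known silyl ether-to-acetonide exchange, should tie O1' and O3' into the dioxane without breaking any bond at either stereocentre, so that no β-hydroxy ketone ever has to be handled.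

**Step 9**
Reactants: 14 the acetonide thioester; 15 isobutylzinc bromide
Product: 16 1-[(4S,5R)-4-(7-methoxy-2-oxo-2H-chromen-6-yl)-2,2,6,6-tetramethyl-1,3-dioxan-5-yl]-3-methylbutan-1-one
Conditions: PdCl2(PPh3)2 (10 mol%), 15 (0.5 M in THF, 2.5 equiv), toluene, rt
Reagents that add atoms: none
Why: Fukuyama coupling (oxidative addition of zerovalent palladium into the C(acyl)–S bond, transmetalation from zinc, reductive elimination) gives the ketone under neutral conditions in which the organozinc halide should not attack lactone, enoate or acetal and C5 is not enolised.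

**Step 10**
Reactants: 16 the acetonide isobutyl ketone
Product: 18 (4R,5R)-4-(7-methoxy-2-oxo-2H-chromen-6-yl)-2,2,6,6-tetramethyl-1,3-dioxan-5-yl 3-methylbutanoate, via Criegee peroxyhemiketal 17 (not isolated)
Conditions: mCPBA (3 equiv), NaHCO3 (5 equiv), CH2Cl2, 0 °C to rt
Reagents that add atoms: m-chloroperbenzoic acid, OOC(=O)c1cccc(Cl)c1
Why: The peracid adds to the ketone carbonyl to give the tetrahedral peroxyhemiketal 17, which collapses as m-chlorobenzoate leaves while ring carbon C5 (C2' of the target) shifts with its bonding pair from the carbonyl carbon to the proximal peroxide oxygen, creating the C2'–O and O–C(acyl) bonds. The closest known reaction type is the Baeyer–Villiger oxidation of α-branched β-alkoxy ketones, in which the secondary carbon migrates. No ring is closed and no stereocentre is made: C2' migrates suprafacially and keeps its configuration, so the trans-4,5 relationship from the aldol becomes the erythro 1',2' relationship of the target. The selectivity needed is migration of C2' in preference to the isobutyl CH2; the substrate offers a secondary against a primary carbon, the usual order of migratory aptitude, although the two β-oxygens weaken that preference. Chemoselectivity rests on the acetonide, which blocks retro-aldol cleavage and acyl shifts, on the electron-poor C3=C4 bond of ring B, which a peracid should not epoxidise, and on the bicarbonate buffer, which shields the acid-labile acetal.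

**Step 11**
Reactants: 18 the acetonide isovalerate
Product: 19 (1R,2R)-1,3-dihydroxy-1-(7-methoxy-2-oxo-2H-chromen-6-yl)-3-methylbutan-2-yl 3-methylbutanoate (target)
Conditions: AcOH/H2O (4:1), rt
Reagents that add atoms: none
Why: Mild aqueous acid hydrolysis of the strained tetramethyl-dioxane should release both hydroxyls and acetone; the absence of base avoids 2'→1' acyl migration and lactone opening, and the absence of alcohol solvent avoids solvolytic ether formation at the o-methoxybenzylic C1'.

**Compound list**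
1 | 4-bromoresorcinol (4-bromobenzene-1,3-diol) | Oc1ccc(Br)c(O)c1 | starting material
2 | 6-bromo-7-hydroxy-2H-chromen-2-one | Oc1cc2oc(=O)ccc2cc1Br | intermediate
3 | 6-bromo-7-methoxy-2H-chromen-2-one | COc1cc2oc(=O)ccc2cc1Br | intermediate
4 | 7-methoxy-2-oxo-2H-chromene-6-carbaldehyde | COc1cc2oc(=O)ccc2cc1C=O | intermediate
5 | 3-hydroxy-3-methylbutanoic acid | CC(C)(O)CC(=O)O | starting material
6 | triethylsilyl 3-methyl-3-(triethylsilyloxy)butanoate | CC[Si](CC)(CC)OC(C)(C)CC(=O)O[Si](CC)(CC)CC | intermediate (not isolated)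
7 | 3-methyl-3-(triethylsilyloxy)butanoic acid | CC[Si](CC)(CC)OC(C)(C)CC(=O)O | intermediate
8 | (S)-4-benzyl-1,3-thiazolidine-2-thione | S=C1N[C@@H](Cc2ccccc2)CS1 | starting material
9 | (S)-4-benzyl-3-[3-methyl-3-(triethylsilyloxy)butanoyl]-1,3-thiazolidine-2-thione | CC[Si](CC)(CC)OC(C)(C)CC(=O)N1[C@@H](Cc2ccccc2)CSC1=S | intermediate
10 | trichlorotitanium Z-enolate of 9 | CC[Si](CC)(CC)OC(C)(C)/C=C(\O[Ti](Cl)(Cl)Cl)N1[C@@H](Cc2ccccc2)CSC1=S | intermediate (not isolated)
11 | (S)-4-benzyl-3-[(2R,3S)-3-hydroxy-3-(7-methoxy-2-oxo-2H-chromen-6-yl)-2-[2-(triethylsilyloxy)propan-2-yl]propanoyl]-1,3-thiazolidine-2-thione | COc1cc2oc(=O)ccc2cc1[C@@H](O)[C@@H](C(=O)N1[C@@H](Cc2ccccc2)CSC1=S)C(C)(C)O[Si](CC)(CC)CC | intermediate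
12 | S-ethyl (2R,3S)-3-hydroxy-3-(7-methoxy-2-oxo-2H-chromen-6-yl)-2-[2-(triethylsilyloxy)propan-2-yl]propanethioate | COc1cc2oc(=O)ccc2cc1[C@@H](O)[C@@H](C(=O)SCC)C(C)(C)O[Si](CC)(CC)CC | intermediate
13 | S-ethyl (2R,3S)-3-hydroxy-2-(2-hydroxypropan-2-yl)-3-(7-methoxy-2-oxo-2H-chromen-6-yl)propanethioate | COc1cc2oc(=O)ccc2cc1[C@@H](O)[C@@H](C(=O)SCC)C(C)(C)O | intermediate (not isolated)
14 | S-ethyl (4S,5R)-4-(7-methoxy-2-oxo-2H-chromen-6-yl)-2,2,6,6-tetramethyl-1,3-dioxane-5-carbothioate | COc1cc2oc(=O)ccc2cc1[C@H]1OC(C)(C)OC(C)(C)[C@@H]1C(=O)SCC | intermediate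
15 | isobutylzinc bromide | CC(C)C[Zn]Br | starting material
16 | 1-[(4S,5R)-4-(7-methoxy-2-oxo-2H-chromen-6-yl)-2,2,6,6-tetramethyl-1,3-dioxan-5-yl]-3-methylbutan-1-one (trans) | COc1cc2oc(=O)ccc2cc1[C@H]1OC(C)(C)OC(C)(C)[C@@H]1C(=O)CC(C)C | intermediate (key-step precursor)
17 | peroxyhemiketal of 16 with m-chloroperbenzoic acid (carbinol carbon unassigned) | COc1cc2oc(=O)ccc2cc1[C@H]1OC(C)(C)OC(C)(C)[C@@H]1C(O)(CC(C)C)OOC(=O)c1cccc(Cl)c1 | intermediate (not isolated)
18 | (4R,5R)-4-(7-methoxy-2-oxo-2H-chromen-6-yl)-2,2,6,6-tetramethyl-1,3-dioxan-5-yl 3-methylbutanoate (trans) | COc1cc2oc(=O)ccc2cc1[C@H]1OC(C)(C)OC(C)(C)[C@@H]1OC(=O)CC(C)C | intermediate (key-step product)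
19 | (1R,2R)-1,3-dihydroxy-1-(7-methoxy-2-oxo-2H-chromen-6-yl)-3-methylbutan-2-yl 3-methylbutanoate | COc1cc2oc(=O)ccc2cc1[C@@H](O)[C@@H](OC(=O)CC(C)C)C(C)(C)O | target

**Totals.** Total step count: 11. Longest linear sequence: 9 steps (steps 1, 2, 3, 6, 7, 8, 9, 10, 11, from 4-bromoresorcinol).

**Steps most likely to fail**

Step 10. The isobutyl methylene may migrate in competition with C2', or peracid addition to the hindered, inductively deactivated carbonyl may be so slow that loss of the acetonide overtakes oxidation. The fallback sets out from 14 and returns at 18: oxygen is inserted on a methyl ketone, where the rival group is the poorest migrator, and the isovalerate is attached afterwards. Thioester 14 is coupled with MeZnCl (PdCl2(PPh3)2, THF/toluene, rt) to give 1-[(4S,5R)-4-(7-methoxy-2-oxo-2H-chromen-6-yl)-2,2,6,6-tetramethyl-1,3-dioxan-5-yl]ethan-1-one F1. Baeyer–Villiger oxidation (mCPBA, NaHCO3, CH2Cl2) should give (4R,5R)-4-(7-methoxy-2-oxo-2H-chromen-6-yl)-2,2,6,6-tetramethyl-1,3-dioxan-5-yl acetate F2. Methanolysis (K2CO3, MeOH, 0 °C, work-up at pH 5 to reclose any opened lactone) gives (4R,5R)-4-(7-methoxy-2-oxo-2H-chromen-6-yl)-2,2,6,6-tetramethyl-1,3-dioxan-5-ol F3. Acylation with 3-methylbutanoyl chloride (pyridine, DMAP, CH2Cl2) returns to 18.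

Step 6. Enolisation or addition may stall at the neopentyl-type α-carbon, the tertiary silyloxy group may be lost by Lewis acid-assisted elimination, or facial selectivity may erode if the Lewis-basic coumarin aldehyde disturbs the open transition state. The fallback sets out from 7 and 4 and returns at 12, using a boron-mediated Evans syn-aldol. Acid 7 is coupled with (S)-4-benzyl-1,3-oxazolidin-2-one (DCC, DMAP, CH2Cl2) to give (S)-4-benzyl-3-[3-methyl-3-(triethylsilyloxy)butanoyl]-1,3-oxazolidin-2-one F4. Enolisation with Bu2BOTf/iPr2NEt (CH2Cl2, −78 to 0 °C), addition of 4 and buffered H2O2 work-up should give, with the same sense of induction, (S)-4-benzyl-3-[(2R,3S)-3-hydroxy-3-(7-methoxy-2-oxo-2H-chromen-6-yl)-2-[2-(triethylsilyloxy)propan-2-yl]propanoyl]-1,3-oxazolidin-2-one F5. LiSEt (EtSH, n-BuLi, THF, 0 °C) then exchanges the auxiliary for the ethyl thioester and gives 12.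

Step 9. Transmetalation at the hindered acylpalladium may be slow, and β-hydride elimination from the isobutylpalladium species may then deliver reduced material in place of the ketone. The fallback sets out from 14 and returns at 16. Fukuyama reduction (Et3SiH, Pd/C, acetone, rt) gives (4S,5R)-4-(7-methoxy-2-oxo-2H-chromen-6-yl)-2,2,6,6-tetramethyl-1,3-dioxane-5-carbaldehyde F6. Addition of isobutylmagnesium bromide premixed with CeCl3 (THF, −78 °C), where the aldehyde is expected to react far faster than the lactone, gives (1RS)-1-[(4S,5R)-4-(7-methoxy-2-oxo-2H-chromen-6-yl)-2,2,6,6-tetramethyl-1,3-dioxan-5-yl]-3-methylbutan-1-ol F7 as an inconsequential epimer mixture. Dess–Martin oxidation (NaHCO3, CH2Cl2) gives 16.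

**Further compounds**
F1 | step 10 | 1-[(4S,5R)-4-(7-methoxy-2-oxo-2H-chromen-6-yl)-2,2,6,6-tetramethyl-1,3-dioxan-5-yl]ethan-1-one | COc1cc2oc(=O)ccc2cc1[C@H]1OC(C)(C)OC(C)(C)[C@@H]1C(C)=O
F2 | step 10 | (4R,5R)-4-(7-methoxy-2-oxo-2H-chromen-6-yl)-2,2,6,6-tetramethyl-1,3-dioxan-5-yl acetate | COc1cc2oc(=O)ccc2cc1[C@H]1OC(C)(C)OC(C)(C)[C@@H]1OC(C)=O
F3 | step 10 | (4R,5R)-4-(7-methoxy-2-oxo-2H-chromen-6-yl)-2,2,6,6-tetramethyl-1,3-dioxan-5-ol | COc1cc2oc(=O)ccc2cc1[C@H]1OC(C)(C)OC(C)(C)[C@@H]1O
F4 | step 6 | (S)-4-benzyl-3-[3-methyl-3-(triethylsilyloxy)butanoyl]-1,3-oxazolidin-2-one | CC[Si](CC)(CC)OC(C)(C)CC(=O)N1[C@@H](Cc2ccccc2)COC1=O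
F5 | step 6 | (S)-4-benzyl-3-[(2R,3S)-3-hydroxy-3-(7-methoxy-2-oxo-2H-chromen-6-yl)-2-[2-(triethylsilyloxy)propan-2-yl]propanoyl]-1,3-oxazolidin-2-one | COc1cc2oc(=O)ccc2cc1[C@@H](O)[C@@H](C(=O)N1[C@@H](Cc2ccccc2)COC1=O)C(C)(C)O[Si](CC)(CC)CC
F6 | step 9 | (4S,5R)-4-(7-methoxy-2-oxo-2H-chromen-6-yl)-2,2,6,6-tetramethyl-1,3-dioxane-5-carbaldehyde | COc1cc2oc(=O)ccc2cc1[C@H]1OC(C)(C)OC(C)(C)[C@@H]1C=O
F7 | step 9 | (1RS)-1-[(4S,5R)-4-(7-methoxy-2-oxo-2H-chromen-6-yl)-2,2,6,6-tetramethyl-1,3-dioxan-5-yl]-3-methylbutan-1-ol | COc1cc2oc(=O)ccc2cc1[C@H]1OC(C)(C)OC(C)(C)[C@@H]1C(O)CC(C)C
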